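## Structural features

The target is a seco-elemanolide built on one cyclohexane ring, C5–C10, in which every ring carbon is substituted: C5 carries the acrolein arm (C4, C3, C15), C6 a free hydroxyl, C7 the C11–C13 unit, C8 the lactone oxygen, C9 the angelate, and the quaternary C10 a methyl group (C14) and the oxirane C1–C2. An α-methylene-γ-butyrolactone is trans-fused across C7–C8, and the oxirane adds a seventh stereocentre (C1) outside the ring. C1 and C5–C10 therefore form one unbroken stereo-array, (1R,5R,6S,7S,8R,9S,10R).

In the chair that places the C5 arm, the C7 arm, O8 and the oxirane equatorial, three groups are axial: the C10 methyl, the C6 hydroxyl syn-axial to it, and the C9 ester oxygen cis to O8. The fragile groups are the two Michael acceptors (methylene lactone and enal), the free aldehyde, the Z-enoate (which isomerises to the tiglate) and the terminal epoxide. The real difficulty is threefold: the quaternary C10 flanked by stereocentres at C5, C9 and C1; the axial C6 hydroxyl; and the need to end with three secondary oxygens in three different states (O6 free, O8 in the lactone, O9 angeloylated).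

The key step exploits the sequence O–C6–C5–C4(=C15). This is a masked β-hydroxy ketone, and therefore the retron of a 2-isoxazoline with C6 as the C=N carbon and the ring oxygen on C4. A nitrile oxide at C6 adding to a C5=C4 alkene closes the C5–C6 bond of the cyclohexane and the heterocycle in one event.

## Logic of the disconnections

36 to 33 and 34. The C9–O acyl bond is cut (together with the Si–O bond at O6 of 35). The Z-enoate cannot survive hydride, ylide or allylic oxidation chemistry, so it is attached last but one. The demand is acylation of a hindered axial hydroxyl without Z to E isomerisation, with O6 silylated so that O9 is the only free hydroxyl.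

33 to 29 (through 32 and 30). The O8–C12 lactone bond is cut and C12 and C3 are taken back to methyl groups of two prop-1-en-2-yl arms. Both Michael acceptors then vanish from every earlier intermediate. The demand is that O8 is the only hydroxyl able to capture C12 at the oxidation stage (O6 silyl, O9 PMB), and that O9 is freed only after O8 is locked in the lactone.

29 to 26 (through 28 and 27). The C1–C2 bond is cut (methylene transfer to a C1 aldehyde). One hydride step on 26 is asked to open the six-membered acetal toward O1 and to remove the O8 acyl group. This leaves O9 as its PMB ether, so that O8 and O9 are never in the same protecting group and no acid is needed once the oxirane exists. The demand is facial control at C1.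

26 to 20 (through 25, 24, 23 and 21). The C4=C15 alkene is traced to a tertiary C4 alcohol, the axial C6 carbinol to a C6 ketone, and the β-hydroxy ketone to the N–O bond of the isoxazoline. The demand is hydride delivery at C6 anti to the axial C10 methyl, and dehydration toward a methyl group.

20 to 17 (key disconnection). C5–C6 and O–C4 are cut. The gain is two rings and the C5 stereocentre, and C6 is carried as sp2 carbon, so the axial hydroxyl is not an issue during ring closure. Two changes are made to the obvious form of the precursor, with the carbon skeleton unchanged: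
- C1 is held as a CH2–O unit tied to O9 in a p-methoxybenzylidene acetal. The dioxane holds the C8 and C5 branches cis on C9 and C10, and later allows O9 and O1 to be told apart.
- O8 is left free, so that it is the one oxygen that can be marked separately after the cycloaddition.

No alkene is present at C1.

17 to 9 and 12 (through 16, 15 and 14). The C7–C8 bond is cut as an aldol bond. C6 arrives at the carboxyl level in an auxiliary-bearing unit, which fixes C7 and C8 together. The demand is α-attack of a dienolate and the 8,9-anti sense at the α-alkoxy aldehyde.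

12 to 10 and 11. The N–acyl bond is cut; both pieces are commercial.

9 to 4 (through 8, 7, 5 and 6). The C5=C4 alkene is cut (olefination of a C5 aldehyde that has no α-hydrogen) and C8 is adjusted from a silyl ether to the aldehyde.

4 to 1 and 2 (through 3). The C9–C10 bond is cut. One catalytic C–C coupling is asked to set the C9 carbinol and the quaternary C10 (methyl, hydroxymethyl = C1, vinyl = future C5) in relative and absolute terms.

## Other disconnections considered

Alternative 1: The cut goes through C5–C4 and C10–C1 at once. It leads to enone A1 (C9 ketone, C10=C5 alkene, lactone and C6 silyl ether already present) and 1-methylcyclobutene A2. Forward, irradiation would give the head-to-tail cyclobutane adduct A3, and thermal opening of its bicyclo[2.2.0]hexane would release a prop-1-en-2-yl group on C5 and a vinyl group on C10 (A4).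
- In its favour: the quaternary carbon and both carbon arms arise in one step, ring oxygenation and absolute configuration come from the terpene chiral pool, and the vinyl group is a direct oxirane precursor. Up to the installation of the arms its step count is clearly better than that of the chosen plan.
- Against it: a cyclohexenone [2+2] normally gives a cis-fused cyclobutane. A3 formulated in that way has C4 and C1 on the same face, so A4 has the C5 arm cis to the C10 vinyl group. The target needs C5–C4 and C10–C1 on opposite faces. A3 is therefore the C5 epimer of what is required; this is corrected here by noting that C5 would have to be inverted later through a C6 ketone, since C10 is quaternary and C5 is not enolisable while C6 is a silyl ether.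
- Further drawbacks: regiochemistry is not tether-enforced, an α-methyl enone is a sluggish partner, and a cis-1,2-dialkenylcyclohexane such as A4 can drift toward the ten-membered ring by Cope rearrangement at the fragmentation temperature.
- Comparison: the later work (axial C9 alcohol, C11 methylene, enal) is comparable, and the C1 configuration is as open as in the chosen plan (equal). On structure the chosen plan sets C5 correctly in the ring-forming step. On mechanism the photochemical route is less predictable. On step economy the alternative is the better one if the C5 problem can be solved.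

Alternative 2: The cut is the C7–C8 bond, with the C7 prop-1-en-2-yl group traced to a trisubstituted C7=C11 alkene and the C8 hydroxyl to an aldehyde, in open-chain aldehyde A5. Forward, a dialkylaluminium chloride would activate the aldehyde for a type-one carbonyl-ene reaction that forms C7–C8, moves a hydrogen from a C11 methyl group to oxygen, and gives cyclohexanol A6 with C7 and C8 trans.
- In its favour: the closure creates exactly the hydroxyl that the lactone needs, already distinct from O9 (PMB) and O6 (silyl). A5 tolerates the C10 vinyl group and carries C3 pre-oxidised, so the late stage needs one allylic oxidation fewer and no methylene transfer at C1. On these three points it is the better plan.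
- Against it: A5 must be made as an open chain with four contiguous stereocentres (C5, C6, C9, C10), including the quaternary carbon flanked by two of them. That is harder than the chosen precursor, where C5 is set during ring closure and C6 is planar.
- Further drawbacks: the chair leading to A6 carries the C6 silyl ether, the C10 methyl and the C9 ether axial, the first two syn-axial, so the trans outcome known from simpler cases is not assured. An α-alkoxy aldehyde can chelate the Lewis acid, and the Lewis acid threatens the PMB ether and the allylic pivalate.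
- Comparison: on mechanism both closures are concerted and tether-controlled (equal). On step economy the endgame is shorter, but the synthesis of A5 is expected to cost more than is saved.

Alternative 3: The cut is the C6–C7 bond. C6 is an aldehyde used as an acyl anion and C7 is the β-carbon of an alkylidene malonate, in aldehyde A7. Forward, a carbene from a chiral triazolium salt would turn the aldehyde into its Breslow intermediate, which adds to C7 in an intramolecular Stetter reaction and gives cyclohexanone A8.
- In its favour: C6 is delivered as a ketone, so the axial hydroxyl can again come from hydride attack anti to the C10 methyl (equal). The step is catalytic and neutral and tolerates the vinyl group. The malonate is a good precursor of the methylene lactone by hydrolysis and decarboxylative methylenation, which avoids allylic oxidation at C12 (better).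
- Against it: in A8 C5 is an unsubstituted methylene group. The three-carbon arm must still be attached at the neopentyl α-position of the ketone, with control of site and configuration. That is exactly the bond the nitrile oxide step forms while closing the ring.
- Further drawbacks: Stetter closures of enolisable aliphatic aldehydes to six-membered carbocycles are less general than those of aromatic aldehydes, and the C7 configuration would depend on the catalyst. The acetonide frees O8 and O9 together under acid, so oxygen differentiation is worse than in the chosen design.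
- Comparison: on structure the alternative leaves the hardest C–C bond unmade. On mechanism it is milder. On step economy the gain at C12 is expected to be lost at C5.

Key step: step 12

Assumption: the iridium-catalysed coupling of step 1 is taken to give the anti adduct (C9 hydroxyl anti to the hydroxymethyl group when the vinyl group lies in the main chain) and to give 3 with the (S)-configured ligand; if the sense of induction is the opposite, the (R)-ligand is used with no other change.

## Steps

Step 1
Reactants: 1 2-(tert-butyldimethylsilyloxy)ethanol; 2 2-methyl-2-vinyloxirane (racemic)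
Product: 3 (2R,3S)-4-(tert-butyldimethylsilyloxy)-2-methyl-2-vinylbutane-1,3-diol
Conditions: preformed π-allyliridium C,O-benzoate catalyst from [Ir(cod)Cl]2, (S)-Tol-BINAP and 4-cyano-3-nitrobenzoic acid (5 mol %), K3PO4 (5 mol %), THF, 45 °C
Reagents that add atoms: none
Why: Iridium-catalysed transfer-hydrogenative tert-(hydroxy)prenylation: the alcohol is dehydrogenated to the aldehyde, the iridium hydride opens the vinyl epoxide to an allyliridium species, and this adds through a closed chair with the hydroxymethyl group equatorial, which sets C9 and the quaternary C10 anti while the ligand fixes the absolute sense. The racemic epoxide converges because its stereocentre is lost in the π-allyl.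

Step 2
Reactants: 3 (2R,3S)-4-(tert-butyldimethylsilyloxy)-2-methyl-2-vinylbutane-1,3-diol
Product: 4 (2S,4S,5R)-4-[(tert-butyldimethylsilyloxy)methyl]-2-(4-methoxyphenyl)-5-methyl-5-vinyl-1,3-dioxane
Conditions: 4-MeOC6H4CH(OMe)2, PPTS (cat.), CH2Cl2, rt
Reagents that add atoms: 4-methoxybenzaldehyde dimethyl acetal, COC(OC)c1ccc(OC)cc1
Why: Acid-catalysed transacetalisation of the 1,3-diol gives the six-membered p-methoxybenzylidene acetal under thermodynamic control with the aryl group equatorial (2S); the primary silyl ether is untouched.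

Step 3
Reactants: 4 (2S,4S,5R)-4-[(tert-butyldimethylsilyloxy)methyl]-2-(4-methoxyphenyl)-5-methyl-5-vinyl-1,3-dioxane
Product: 5 (2S,4S,5R)-4-[(tert-butyldimethylsilyloxy)methyl]-2-(4-methoxyphenyl)-5-methyl-1,3-dioxane-5-carbaldehyde
Conditions: OsO4 (cat.), NaIO4, 2,6-lutidine, dioxane/H2O, rt
Reagents that add atoms: sodium periodate, [Na+].[O-]I(=O)(=O)=O (terminal oxidant; the carbonyl oxygen is delivered by way of OsO4, O=[Os](=O)(=O)=O)
Why: Lemieux–Johnson cleavage (osmylation then periodate) of the only alkene; it is preferred to ozone, which can oxidise the benzylidene acetal C–H bond.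

Step 4
Reactants: 5 (2S,4S,5R)-4-[(tert-butyldimethylsilyloxy)methyl]-2-(4-methoxyphenyl)-5-methyl-1,3-dioxane-5-carbaldehyde; 6 isopropyltriphenylphosphonium iodide
Product: 7 (2S,4S,5R)-4-[(tert-butyldimethylsilyloxy)methyl]-2-(4-methoxyphenyl)-5-methyl-5-(2-methylprop-1-enyl)-1,3-dioxane
Conditions: 6, n-BuLi, THF, 0 °C; then 5, 0 °C → rt
Reagents that add atoms: none
Why: Wittig olefination with the non-stabilised isopropylidene ylide builds C5=C4 with both methyl groups; the aldehyde has no α-hydrogen, so the basic ylide can neither enolise it nor cause elimination.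

Step 5
Reactants: 7 (2S,4S,5R)-4-[(tert-butyldimethylsilyloxy)methyl]-2-(4-methoxyphenyl)-5-methyl-5-(2-methylprop-1-enyl)-1,3-dioxane
Product: 8 [(2S,4S,5R)-2-(4-methoxyphenyl)-5-methyl-5-(2-methylprop-1-enyl)-1,3-dioxan-4-yl]methanol
Conditions: Bu4NF, THF, 0 °C → rt
Reagents that add atoms: none
Why: Fluoride cleavage of the primary silyl ether; acetal and alkene are inert.

Step 6
Reactants: 8 [(2S,4S,5R)-2-(4-methoxyphenyl)-5-methyl-5-(2-methylprop-1-enyl)-1,3-dioxan-4-yl]methanol
Product: 9 (2S,4S,5R)-2-(4-methoxyphenyl)-5-methyl-5-(2-methylprop-1-enyl)-1,3-dioxane-4-carbaldehyde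
Conditions: Dess–Martin periodinane, NaHCO3, CH2Cl2, 0 °C → rt
Reagents that add atoms: none
Why: Dess–Martin oxidation under bicarbonate buffer gives the C8 aldehyde; the α-alkoxy aldehyde is used crude to avoid epimerisation at C9.

Step 7
Reactants: 10 (R)-4-benzyloxazolidin-2-one; 11 3-methylbut-2-enoyl chloride
Product: 12 (R)-4-benzyl-3-(3-methylbut-2-enoyl)oxazolidin-2-one
Conditions: Et3N, DMAP (cat.), CH2Cl2, 0 °C → rt
Reagents that add atoms: none
Why: N-acylation of the oxazolidinone by the acid chloride under DMAP catalysis.

Step 8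
Reactants: 12 (R)-4-benzyl-3-(3-methylbut-2-enoyl)oxazolidin-2-one; 9 (2S,4S,5R)-2-(4-methoxyphenyl)-5-methyl-5-(2-methylprop-1-enyl)-1,3-dioxane-4-carbaldehyde
Product: 14 (R)-4-benzyl-3-[(2R,3R)-3-hydroxy-3-[(2S,4S,5R)-2-(4-methoxyphenyl)-5-methyl-5-(2-methylprop-1-enyl)-1,3-dioxan-4-yl]-2-(prop-1-en-2-yl)propanoyl]oxazolidin-2-one, via boron dienolate 13 (not isolated)
Conditions: 12, Bu2BOTf, Et3N, CH2Cl2, −78 → 0 °C; then 9, −78 → 0 °C; H2O2, pH 7 buffer, MeOH, 0 °C
Reagents that add atoms: none
Why: Evans syn aldol of the Z(O) boron dienolate, which reacts at its α-carbon through a closed Zimmerman–Traxler chair: the (R)-benzyl auxiliary sets C7 and C8 (isopropenyl and hydroxyl syn along C6–C9). The Cornforth/Felkin preference of the α-alkoxy aldehyde for the 8,9-anti adduct points the same way.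

Step 9
Reactants: 14 (R)-4-benzyl-3-[(2R,3R)-3-hydroxy-3-[(2S,4S,5R)-2-(4-methoxyphenyl)-5-methyl-5-(2-methylprop-1-enyl)-1,3-dioxan-4-yl]-2-(prop-1-en-2-yl)propanoyl]oxazolidin-2-one
Product: 15 (1R,2S)-1-[(2S,4S,5R)-2-(4-methoxyphenyl)-5-methyl-5-(2-methylprop-1-enyl)-1,3-dioxan-4-yl]-2-(prop-1-en-2-yl)propane-1,3-diol
Conditions: LiBH4, MeOH (1 equiv), THF, 0 °C
Reagents that add atoms: none
Why: Hydroxyl-assisted reductive removal of the auxiliary with LiBH4 gives the C6 primary alcohol and returns 10; alkenes and acetal are inert.

Step 10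
Reactants: 15 (1R,2S)-1-[(2S,4S,5R)-2-(4-methoxyphenyl)-5-methyl-5-(2-methylprop-1-enyl)-1,3-dioxan-4-yl]-2-(prop-1-en-2-yl)propane-1,3-diol
Product: 16 (2R,3R)-3-hydroxy-3-[(2S,4S,5R)-2-(4-methoxyphenyl)-5-methyl-5-(2-methylprop-1-enyl)-1,3-dioxan-4-yl]-2-(prop-1-en-2-yl)propanal
Conditions: TEMPO (cat.), PhI(OAc)2, CH2Cl2, 0 °C → rt
Reagents that add atoms: none
Why: Nitroxyl-catalysed oxidation takes the primary alcohol of the 1,3-diol and leaves the secondary C8 hydroxyl; the β-hydroxy aldehyde is used at once because its α-hydrogen is allylic.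

Step 11
Reactants: 16 (2R,3R)-3-hydroxy-3-[(2S,4S,5R)-2-(4-methoxyphenyl)-5-methyl-5-(2-methylprop-1-enyl)-1,3-dioxan-4-yl]-2-(prop-1-en-2-yl)propanal
Product: 17 (1E,2S,3R)-3-hydroxy-3-[(2S,4S,5R)-2-(4-methoxyphenyl)-5-methyl-5-(2-methylprop-1-enyl)-1,3-dioxan-4-yl]-2-(prop-1-en-2-yl)propanal oxime (C6 aldoxime tethered to the C5=C4 alkene; C8 hydroxyl free)
Conditions: NH2OH·HCl, NaOAc, EtOH, 0 °C
Reagents that add atoms: hydroxylamine hydrochloride, NO.Cl
Why: Oxime condensation under acetate buffer, mild enough for the acetal and for the β,γ-unsaturated aldehyde.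

Step 12
Reactants: 17 (1E,2S,3R)-3-hydroxy-3-[(2S,4S,5R)-2-(4-methoxyphenyl)-5-methyl-5-(2-methylprop-1-enyl)-1,3-dioxan-4-yl]-2-(prop-1-en-2-yl)propanal oxime
Product: 20 tricyclic isoxazoline (C6=N–O–C4 ring fused to the cyclohexane at C5–C6; C4 with two methyl groups; C7 prop-1-en-2-yl; C8 hydroxyl free; O9 and O1 in the (S)-p-methoxybenzylidene acetal; C5-H anti to the C10 methyl; C7/C8 trans; C8-O/C9-O cis), via hydroximoyl chloride 18 (not isolated), via nitrile oxide 19 (not isolated)
Conditions: aq. NaOCl, Et3N (cat.), CH2Cl2, 0 °C → rt, 17 added slowly (high dilution)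
Reagents that add atoms: none
Why: Hypochlorite converts the aldoxime by way of the hydroximoyl chloride into the nitrile oxide, which adds to the tethered trisubstituted alkene in a concerted, suprafacial [3+2] cycloaddition; the closest known reaction type is the intramolecular nitrile oxide–alkene cycloaddition that gives cyclohexane-fused 2-isoxazolines. The carbocycle closes in 6-exo fashion: C6 bonds to C5, the proximal alkene carbon, and C4 stays outside the new six-membered ring. The isoxazoline closes in the same event by O–C4 bonding at the distal, fully substituted terminus and is fused to the carbocycle at C5–C6. The only new stereocentre, C5, is set by a chair-like transition state with the C7 isopropenyl group and the C8 hydroxyl equatorial, the C10 methyl and O9 axial, and the CMe2 terminus equatorial at C5; an axial CMe2 group would clash with the axial O9, so C5-H ends anti to the C10 methyl. The step needs regioselectivity, which the four-atom tether enforces, because the bridged mode would require a seven-membered carbocycle. It needs chemoselectivity for the dipole: the C7 isopropenyl group is too close to be reached and C1 carries no alkene. It needs cyclisation to outrun furoxan formation, which high dilution and the dioxane ring secure, the ring holding the C8 and C5 branches cis on C9 and C10.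

Step 13
Reactants: 20 tricyclic isoxazoline with free C8 hydroxyl
Product: 21 C8 pivalate of isoxazoline 20
Conditions: t-BuCOCl, pyridine, DMAP (cat.), CH2Cl2, 0 °C → rt
Reagents that add atoms: pivaloyl chloride, CC(C)(C)C(Cl)=O
Why: Acylation of the only hydroxyl; the pivalate keeps O8 distinct from the C6 hydroxyl that appears in step 15 and is removed without an extra step in step 18.

Step 14
Reactants: 21 C8 pivalate of isoxazoline 20
Product: 23 β-hydroxy ketone (C6 ketone; C5 equatorial 2-hydroxypropan-2-yl group; C8 pivalate; acetal intact), via β-hydroxy imine 22 (not isolated)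
Conditions: Mo(CO)6, MeCN/H2O, 80 °C
Reagents that add atoms: water, O (the C6 carbonyl oxygen, by hydrolysis of the imine)
Why: Mo(CO)6-mediated reductive N–O cleavage of a 2-isoxazoline to the β-hydroxy imine and its hydrolysis, a method that leaves alkenes alone. The equatorial C8–O bond is poorly aligned with the C6–C7 enol π system, so β-elimination of pivalate should be slow.

Step 15
Reactants: 23 β-hydroxy ketone
Product: 24 diol (C6 hydroxyl axial and cis to the C10 methyl; C4 tertiary hydroxyl; C8 pivalate)
Conditions: LiBH(s-Bu)3, THF, −78 °C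
Reagents that add atoms: none
Why: The bulky borohydride attacks C6 along the equatorial trajectory because the axial one is closed by the syn-axial C10 methyl, which gives the axial (6R) alcohol; the pivalate survives at this temperature.

Step 16
Reactants: 24 diol
Product: 25 C6 triethylsilyl ether (C4 tertiary hydroxyl free)
Conditions: Et3SiCl, imidazole, DMAP (cat.), DMF, rt → 40 °C
Reagents that add atoms: chlorotriethylsilane, CC[Si](Cl)(CC)CC
Why: Silyl chloride with imidazole silylates the secondary C6 hydroxyl; the tertiary C4 hydroxyl does not react under these conditions.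

Step 17
Reactants: 25 C6 triethylsilyl ether
Product: 26 diene (C5 prop-1-en-2-yl; C7 prop-1-en-2-yl; C6 OSiEt3; C8 pivalate; acetal intact)
Conditions: Burgess reagent (MeO2CN(−)SO2N(+)Et3), toluene, 50 °C
Reagents that add atoms: none
Why: Burgess dehydration (syn elimination from the tertiary sulfamate) takes a methyl hydrogen and not the hindered C5-H, because the tetrasubstituted exocyclic alkene would suffer allylic strain with C6 and C10; this regenerates the prop-1-en-2-yl arm.

Step 18
Reactants: 26 diene
Product: 27 diol (C8 hydroxyl free; C1 primary alcohol free; O9 4-methoxybenzyl ether; C6 OSiEt3)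
Conditions: i-Bu2AlH (excess), CH2Cl2, −78 → 0 °C
Reagents that add atoms: none
Why: Reductive opening of the p-methoxybenzylidene acetal: aluminium binds the less hindered oxygen O1 and hydride cleaves that C–O bond, so the PMB group stays on the more hindered O9. The same reagent removes the pivalate.

Step 19
Reactants: 27 diol
Product: 28 C1 aldehyde (formyl group on C10; C8 hydroxyl free)
Conditions: TEMPO (cat.), PhI(OAc)2, CH2Cl2, rt
Reagents that add atoms: none
Why: Nitroxyl-catalysed oxidation is selective for the primary C1 alcohol over the secondary C8 hydroxyl and does not touch the alkenes or the PMB ether.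

Step 20
Reactants: 28 C1 aldehyde
Product: 29 (1R)-oxirane (C1–C2 epoxide on C10; C8 hydroxyl free; O9 PMB; C6 OSiEt3; two prop-1-en-2-yl arms)
Conditions: Me3S(+) I(−), KN(SiMe3)2, THF, −10 → 0 °C
Reagents that add atoms: trimethylsulfonium iodide, C[S+](C)C.[I-]
Why: Corey–Chaykovsky methylene transfer: the ylide adds to the aldehyde and the betaine closes to the oxirane. With a non-chelating potassium counter-ion the carbonyl is expected to eclipse the C10 methyl (dipole turned away from the C9–O bond) and the ylide to attack from the sector next to C9-H, away from the C5 arm, which gives (1R).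

Step 21
Reactants: 29 (1R)-oxirane
Product: 30 triol (C12 and C3 primary allylic alcohols on the C7 and C5 arms; C8 hydroxyl)
Conditions: SeO2 (cat.), t-BuOOH, CH2Cl2, rt
Reagents that add atoms: tert-butyl hydroperoxide, CC(C)(C)OO (terminal oxidant; the two hydroxyl oxygens are delivered by way of SeO2, O=[Se]=O)
Why: Selenium dioxide allylic oxidation (ene reaction then [2,3] shift) of both prop-1-en-2-yl groups at their methyl groups, the usual site for 1,1-disubstituted alkenes. Partial over-oxidation to enal or lactol is harmless because step 22 takes both arms further.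

Step 22
Reactants: 30 triol
Product: 32 α-methylene lactone enal (12,8-olide; C3 aldehyde; C6 OSiEt3; O9 PMB; oxirane), via lactol 31 (not isolated)
Conditions: MnO2 (activated, excess), CH2Cl2, rt
Reagents that add atoms: none
Why: MnO2 oxidises both allylic alcohols; the C12 aldehyde is captured by the only free hydroxyl (O8, trans-diequatorial to the C7 arm) as the lactol, which is oxidised on to the trans-fused α-methylene-γ-lactone. C3 stops at the enal because O6 is silylated.

Step 23
Reactants: 32 α-methylene lactone enal
Product: 33 C9 alcohol (C6 OSiEt3 retained)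
Conditions: DDQ, CH2Cl2/pH 7 buffer, 0 °C
Reagents that add atoms: none
Why: Oxidative cleavage of the PMB ether by DDQ (benzylic hydride abstraction then hydrolysis); O8 is already in the lactone, so no neighbouring hydroxyl can trap the oxocarbenium ion as an acetal.

Step 24
Reactants: 33 C9 alcohol; 34 angelic acid ((Z)-2-methylbut-2-enoic acid)
Product: 35 C9 angelate (C6 OSiEt3 retained)
Conditions: 34, 2,4,6-Cl3C6H2COCl, Et3N, toluene, rt; then 33, DMAP, toluene, rt → 60 °C
Reagents that add atoms: none
Why: Yamaguchi esterification: the preformed mixed anhydride of angelic acid acylates the hindered axial C9 hydroxyl under DMAP catalysis. Preforming the anhydride and a moderate temperature limit Z to E isomerisation, and O6 is silylated.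

Step 25
Reactants: 35 C9 angelate
Product: 36 CNP0130022.2, (1R,5R,6S,7S,8R,9S,10R)-9-[(Z)-2-methylbut-2-enoyloxy]-1,2-epoxy-6-hydroxy-3-oxoelema-4(15),11(13)-dien-12,8-olide
Conditions: HF·pyridine, pyridine, THF, 0 °C
Reagents that add atoms: none
Why: Buffered fluoride cleaves the triethylsilyl ether; the pyridine buffer protects the oxirane, and the conjugated carbonyl groups are inert.

## Compound list

1 | 2-(tert-butyldimethylsilyloxy)ethanol | OCCO[Si](C)(C)C(C)(C)C | starting material
2 | 2-methyl-2-vinyloxirane (racemic) | CC1(C=C)CO1 | starting material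
3 | (2R,3S)-4-(tert-butyldimethylsilyloxy)-2-methyl-2-vinylbutane-1,3-diol | C=C[C@](C)(CO)[C@H](O)CO[Si](C)(C)C(C)(C)C | intermediate
4 | (2S,4S,5R)-4-[(tert-butyldimethylsilyloxy)methyl]-2-(4-methoxyphenyl)-5-methyl-5-vinyl-1,3-dioxane | C=C[C@]1(C)CO[C@H](c2ccc(OC)cc2)O[C@@H]1CO[Si](C)(C)C(C)(C)C | intermediate
5 | (2S,4S,5R)-4-[(tert-butyldimethylsilyloxy)methyl]-2-(4-methoxyphenyl)-5-methyl-1,3-dioxane-5-carbaldehyde | O=C[C@]1(C)CO[C@H](c2ccc(OC)cc2)O[C@@H]1CO[Si](C)(C)C(C)(C)C | intermediate
6 | isopropyltriphenylphosphonium iodide | CC(C)[P+](c1ccccc1)(c1ccccc1)c1ccccc1.[I-] | starting material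
7 | (2S,4S,5R)-4-[(tert-butyldimethylsilyloxy)methyl]-2-(4-methoxyphenyl)-5-methyl-5-(2-methylprop-1-enyl)-1,3-dioxane | CC(C)=C[C@]1(C)CO[C@H](c2ccc(OC)cc2)O[C@@H]1CO[Si](C)(C)C(C)(C)C | intermediate
8 | [(2S,4S,5R)-2-(4-methoxyphenyl)-5-methyl-5-(2-methylprop-1-enyl)-1,3-dioxan-4-yl]methanol | CC(C)=C[C@]1(C)CO[C@H](c2ccc(OC)cc2)O[C@@H]1CO | intermediate
9 | (2S,4S,5R)-2-(4-methoxyphenyl)-5-methyl-5-(2-methylprop-1-enyl)-1,3-dioxane-4-carbaldehyde | CC(C)=C[C@]1(C)CO[C@H](c2ccc(OC)cc2)O[C@@H]1C=O | intermediate
10 | (R)-4-benzyloxazolidin-2-one | O=C1N[C@H](Cc2ccccc2)CO1 | starting material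
11 | 3-methylbut-2-enoyl chloride | CC(C)=CC(=O)Cl | starting material
12 | (R)-4-benzyl-3-(3-methylbut-2-enoyl)oxazolidin-2-one | CC(C)=CC(=O)N1[C@H](Cc2ccccc2)COC1=O | intermediate
13 | Z(O) dibutylboron dienolate of 12 | C=C(C)/C=C(\OB(CCCC)CCCC)N1[C@H](Cc2ccccc2)COC1=O | intermediate
14 | Evans syn aldol adduct (7R,8R; imide at C6) | O=C(N1[C@H](Cc2ccccc2)COC1=O)[C@H](C(C)=C)[C@@H](O)[C@H]1O[C@@H](c2ccc(OC)cc2)OC[C@@]1(C)C=C(C)C | intermediate
15 | (1R,2S)-1-[(2S,4S,5R)-dioxan-4-yl]-2-(prop-1-en-2-yl)propane-1,3-diol (C6 primary alcohol, C8 secondary alcohol) | OC[C@H](C(C)=C)[C@@H](O)[C@H]1O[C@@H](c2ccc(OC)cc2)OC[C@@]1(C)C=C(C)C | intermediate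
16 | (2R,3R)-β-hydroxy aldehyde (C6 aldehyde) | O=C[C@H](C(C)=C)[C@@H](O)[C@H]1O[C@@H](c2ccc(OC)cc2)OC[C@@]1(C)C=C(C)C | intermediate
17 | (1E,2S,3R)-aldoxime, precursor of the key step | O/N=C/[C@H](C(C)=C)[C@@H](O)[C@H]1O[C@@H](c2ccc(OC)cc2)OC[C@@]1(C)C=C(C)C | intermediate
18 | hydroximoyl chloride of 17 | O/N=C(\Cl)[C@H](C(C)=C)[C@@H](O)[C@H]1O[C@@H](c2ccc(OC)cc2)OC[C@@]1(C)C=C(C)C | intermediate
19 | C6 nitrile oxide | [O-][N+]#C[C@H](C(C)=C)[C@@H](O)[C@H]1O[C@@H](c2ccc(OC)cc2)OC[C@@]1(C)C=C(C)C | intermediate
20 | tricyclic isoxazoline, product of the key step | C=C(C)[C@H]1C2=NOC(C)(C)[C@H]2[C@]3(C)CO[C@H](c4ccc(OC)cc4)O[C@@H]3[C@@H]1O | intermediate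
21 | C8 pivalate of 20 | C=C(C)[C@H]1C2=NOC(C)(C)[C@H]2[C@]3(C)CO[C@H](c4ccc(OC)cc4)O[C@@H]3[C@@H]1OC(=O)C(C)(C)C | intermediate
22 | β-hydroxy imine (C6=NH, C4–OH) | CC(C)(O)[C@@H]1C(=N)[C@H](C(C)=C)[C@@H](OC(=O)C(C)(C)C)[C@H]2O[C@@H](c3ccc(OC)cc3)OC[C@@]12C | intermediate
23 | β-hydroxy ketone (C6=O, C4–OH) | CC(C)(O)[C@@H]1C(=O)[C@H](C(C)=C)[C@@H](OC(=O)C(C)(C)C)[C@H]2O[C@@H](c3ccc(OC)cc3)OC[C@@]12C | intermediate
24 | diol with axial (6R) hydroxyl | CC(C)(O)[C@@H]1[C@H](O)[C@H](C(C)=C)[C@@H](OC(=O)C(C)(C)C)[C@H]2O[C@@H](c3ccc(OC)cc3)OC[C@@]12C | intermediate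
25 | C6 triethylsilyl ether | CC(C)(O)[C@@H]1[C@H](O[Si](CC)(CC)CC)[C@H](C(C)=C)[C@@H](OC(=O)C(C)(C)C)[C@H]2O[C@@H](c3ccc(OC)cc3)OC[C@@]12C | intermediate
26 | diene with C5 and C7 prop-1-en-2-yl arms | C=C(C)[C@@H]1[C@H](O[Si](CC)(CC)CC)[C@H](C(C)=C)[C@@H](OC(=O)C(C)(C)C)[C@H]2O[C@@H](c3ccc(OC)cc3)OC[C@@]12C | intermediate
27 | diol: C8–OH, C1–OH, O9 PMB ether | C=C(C)[C@@H]1[C@H](O[Si](CC)(CC)CC)[C@H](C(C)=C)[C@@H](O)[C@@H](OCc2ccc(OC)cc2)[C@@]1(C)CO | intermediate
28 | C1 aldehyde | C=C(C)[C@@H]1[C@H](O[Si](CC)(CC)CC)[C@H](C(C)=C)[C@@H](O)[C@@H](OCc2ccc(OC)cc2)[C@@]1(C)C=O | intermediate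
29 | (1R)-oxirane | C=C(C)[C@@H]1[C@H](O[Si](CC)(CC)CC)[C@H](C(C)=C)[C@@H](O)[C@@H](OCc2ccc(OC)cc2)[C@@]1(C)[C@@H]3CO3 | intermediate
30 | triol (C12–OH, C3–OH, C8–OH) | C=C(CO)[C@@H]1[C@H](O[Si](CC)(CC)CC)[C@H](C(=C)CO)[C@@H](O)[C@@H](OCc2ccc(OC)cc2)[C@@]1(C)[C@@H]3CO3 | intermediate
31 | lactol (C12 hemiacetal on O8, anomer mixture; C3 aldehyde) | C=C1C(O)O[C@@H]2[C@@H]1[C@@H](O[Si](CC)(CC)CC)[C@@H](C(=C)C=O)[C@](C)([C@@H]1CO1)[C@@H]2OCc1ccc(OC)cc1 | intermediate
32 | α-methylene lactone enal, O9 PMB, O6 SiEt3 | C=C1C(=O)O[C@@H]2[C@@H]1[C@@H](O[Si](CC)(CC)CC)[C@@H](C(=C)C=O)[C@](C)([C@@H]1CO1)[C@@H]2OCc1ccc(OC)cc1 | intermediate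
33 | C9 alcohol, O6 SiEt3 | C=C1C(=O)O[C@@H]2[C@@H]1[C@@H](O[Si](CC)(CC)CC)[C@@H](C(=C)C=O)[C@](C)([C@@H]1CO1)[C@@H]2O | intermediate
34 | angelic acid, (Z)-2-methylbut-2-enoic acid | C/C=C(/C)C(=O)O | starting material
35 | C9 angelate, O6 SiEt3 | C=C1C(=O)O[C@@H]2[C@@H]1[C@@H](O[Si](CC)(CC)CC)[C@@H](C(=C)C=O)[C@](C)([C@@H]1CO1)[C@@H]2OC(=O)/C(C)=C\C | intermediate
36 | CNP0130022.2 | C=C1C(=O)O[C@@H]2[C@@H]1[C@@H](O)[C@@H](C(=C)C=O)[C@](C)([C@@H]1CO1)[C@@H]2OC(=O)/C(C)=C\C | target

## Step count and least certain steps

Total: 25 steps. Longest linear sequence: 24 steps (steps 1–6 and 8–25); step 7 is a one-step branch.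

Step 12 (key step). What may go wrong:
- dimerisation of the nitrile oxide to the furoxan outpacing attack on a trisubstituted alkene that sits on a quaternary carbon;
- erosion of facial control at C5 through a boat-like or ring-flipped transition state;
- chlorination of the electron-rich alkene or the anisyl ring by hypochlorite;
- migration of the C11=C13 double bond into conjugation with C6.

Fallback, from 15 back to 20: the primary hydroxyl of 15 is converted into the iodide F1 (I2, PPh3, imidazole) and then into the nitro compound F2 (NaNO2, DMSO). Silylation (Me3SiCl, Et3N) gives the silyl nitronate F3, a dipole that needs no oxidant and does not dimerise. Its intramolecular cycloaddition forms the same C5–C6 and O–C4 bonds in the N-silyloxyisoxazolidine F4, and acid-promoted loss of silanol (TsOH cat., CH2Cl2) gives 20.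

Step 1. What may go wrong: sluggish dehydrogenation of an α-silyloxy alcohol, and erosion of anti selectivity or of enantioselectivity because the aldehyde formed in situ is small and can chelate.

Fallback, from 1 and 2 back to 3: 2 is opened with B2pin2 under Ni(cod)2/PCy3 catalysis (zerovalent nickel) to the (E)-allylboronate F5, and 1 is oxidised (Swern) to the aldehyde F6. Allylboration of F6 with F5 under a chiral BINOL-derived phosphoric acid passes through a closed chair with the hydroxymethyl group equatorial and gives 3.

Step 8. What may go wrong: γ-attack of the dienolate in place of α-attack, weak double diastereoselection if the aldehyde bias opposes the auxiliary, and epimerisation of 9 at C9 before addition.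

Fallback, from 9 back to 15: Nozaki–Hiyama–Kishi-type allylation of 9 with (E)-4-bromo-3-methylbut-2-enyl acetate F7 and CrCl2 (divalent chromium) in THF. γ-Attack through a chair with the acetoxymethyl group equatorial, in the Felkin sense relative to C9, gives the acetate F8, and methanolysis (K2CO3, MeOH) gives 15.

Step 20. What may go wrong: poor facial selectivity at C1, because the aldehyde sits on a quaternary carbon whose two ring branches are similar in size, and counter-ion chelation to O9 that would reverse the preferred face.

Fallback, from 28 back to 29: the ylide addition is kept, but C1 is then put under catalyst control. Hydrolytic kinetic resolution of the epimer mixture with [N,N'-bis(3,5-di-tert-butylsalicylidene)-1,2-cyclohexanediaminato]cobalt acetate (trivalent cobalt; the enantiomer matched to the unwanted epimer) and water converts the (1S)-oxirane F9 into the diol F10 and leaves 29. NaIO4 cleaves F10 back to 28 for another pass.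

Step 21. What may go wrong: incomplete oxidation of one arm, attack at the methine positions C5 or C7 in place of the methyl groups, and opening of the oxirane by the acidic selenium species.

Fallback, from 29 back to 30: ene-type allylic chlorination of both prop-1-en-2-yl groups (NaOCl, CeCl3·7H2O, CH2Cl2/H2O) gives the bis(allylic chloride) F11. Displacement with CsOAc in DMF gives the diacetate F12, and methanolysis (K2CO3, MeOH) gives 30.

## Further compounds

F1 | step 12 | primary iodide from 15 (C6–I) | IC[C@H](C(C)=C)[C@@H](O)[C@H]1O[C@@H](c2ccc(OC)cc2)OC[C@@]1(C)C=C(C)C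
F2 | step 12 | primary nitro compound (C6–NO2) | [O-][N+](=O)C[C@H](C(C)=C)[C@@H](O)[C@H]1O[C@@H](c2ccc(OC)cc2)OC[C@@]1(C)C=C(C)C
F3 | step 12 | trimethylsilyl nitronate (O8 also silylated) | C[Si](C)(C)O[N+]([O-])=C[C@H](C(C)=C)[C@@H](O[Si](C)(C)C)[C@H]1O[C@@H](c2ccc(OC)cc2)OC[C@@]1(C)C=C(C)C
F4 | step 12 | N-(trimethylsilyloxy)isoxazolidine cycloadduct (C6 configuration open) | C=C(C)[C@H]1C2N(O[Si](C)(C)C)OC(C)(C)[C@H]2[C@]3(C)CO[C@H](c4ccc(OC)cc4)O[C@@H]3[C@@H]1O[Si](C)(C)C
F5 | step 1 | (E)-2-methyl-4-(4,4,5,5-tetramethyl-1,3,2-dioxaborolan-2-yl)but-2-en-1-ol | CC1(C)OB(C/C=C(\C)CO)OC1(C)C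
F6 | step 1 | 2-(tert-butyldimethylsilyloxy)acetaldehyde | O=CCO[Si](C)(C)C(C)(C)C
F7 | step 8 | (E)-4-bromo-3-methylbut-2-enyl acetate | CC(=O)OC/C=C(\C)CBr
F8 | step 8 | C6 acetate of 15 | CC(=O)OC[C@H](C(C)=C)[C@@H](O)[C@H]1O[C@@H](c2ccc(OC)cc2)OC[C@@]1(C)C=C(C)C
F9 | step 20 | (1S)-oxirane, C1 epimer of 29 | C=C(C)[C@@H]1[C@H](O[Si](CC)(CC)CC)[C@H](C(C)=C)[C@@H](O)[C@@H](OCc2ccc(OC)cc2)[C@@]1(C)[C@H]3CO3
F10 | step 20 | (1S)-1,2-diol from F9 | C=C(C)[C@@H]1[C@H](O[Si](CC)(CC)CC)[C@H](C(C)=C)[C@@H](O)[C@@H](OCc2ccc(OC)cc2)[C@@]1(C)[C@H](O)CO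
F11 | step 21 | bis(allylic chloride) (C12–Cl, C3–Cl) | C=C(CCl)[C@@H]1[C@H](O[Si](CC)(CC)CC)[C@H](C(=C)CCl)[C@@H](O)[C@@H](OCc2ccc(OC)cc2)[C@@]1(C)[C@@H]3CO3
F12 | step 21 | bis(allylic acetate) (C12–OAc, C3–OAc) | C=C(COC(C)=O)[C@@H]1[C@H](O[Si](CC)(CC)CC)[C@H](C(=C)COC(C)=O)[C@@H](O)[C@@H](OCc2ccc(OC)cc2)[C@@]1(C)[C@@H]3CO3
A1 | alternative 1 | lactone-fused 2-methylcyclohexenone (C9 ketone, C10=C5 alkene, C6 silyl ether) | C[C@H]1C(=O)O[C@@H]2[C@@H]1[C@@H](O[Si](C)(C)C(C)(C)C)C=C(C)C2=O
A2 | alternative 1 | 1-methylcyclobutene | CC1=CCC1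
A3 | alternative 1 | head-to-tail photoadduct with bicyclo[2.2.0]hexane, cis-fused | C[C@H]1C(=O)O[C@@H]2[C@@H]1[C@@H](O[Si](C)(C)C(C)(C)C)[C@H]([C@@]3(C)CC[C@H]34)[C@@]4(C)C2=O
A4 | alternative 1 | fragmentation product with C5 prop-1-en-2-yl cis to C10 vinyl | C[C@H]1C(=O)O[C@@H]2[C@@H]1[C@@H](O[Si](C)(C)C(C)(C)C)[C@H](C(C)=C)[C@](C)(C=C)C2=O
A5 | alternative 2 | open-chain C8 aldehyde with C7=C11 alkene | O=C[C@@H](OCc1ccc(OC)cc1)[C@@](C)(C=C)[C@H](C(=C)COC(=O)C(C)(C)C)[C@H](O[Si](C)(C)C(C)(C)C)C=C(C)C
A6 | alternative 2 | cyclohexanol from the carbonyl-ene closure | O[C@@H]1[C@@H](C(C)=C)[C@@H](O[Si](C)(C)C(C)(C)C)[C@@H](C(=C)COC(=O)C(C)(C)C)[C@](C)(C=C)[C@@H]1OCc1ccc(OC)cc1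
A7 | alternative 3 | open-chain C6 aldehyde with alkylidene malonate | O=CC[C@](C)(C=C)[C@@H]1OC(C)(C)O[C@@H]1C=C(C(=O)OC)C(=O)OC
A8 | alternative 3 | cyclohexan-6-one from the Stetter closure | CC1(C)O[C@@H]2[C@@H](C(C(=O)OC)C(=O)OC)C(=O)C[C@](C)(C=C)[C@@H]2O1
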